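**Plan**

1. Retrosynthesis: after removal of the acetonide and ester, ring D is cut at C13–C16 and ring C at C8–C14, and C8–C12 is joined again. Ring C is thus traced back to the four-membered ring C8–C9–C11–C12 of a 1-vinylcyclobutanol that carries a propargyl group on C8. The enabling feature is the 12-ketone of ring C: its α-carbon C13 bears the C16 methylene unit of ring D and its 1,4-partner C8 is quaternary, so C12(=O)–C13–C14 is a vinyl ketone retron and C13 a radical site that reaches the C15–C16–C17 alkyne.
2. Further cuts: cyclobutanone by keteniminium–alkene [2+2] (C8–C9, C11–C12); C6–C8 and C8–C15 by enolate alkylation; the vinyl group from a temporary seven-membered lactone; the 2,3-diol from the 2,3-alkene; C10–O and C4–CH3 from an aromatic ring A.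
3. Forward order: ring A (arene, chiral cyclohexadiene, bridged γ-lactone, cis-diol acetonide), then ring B together with the cyclobutanone, then rings C and D in one radical cascade, then C6 equilibration and deprotection.
4. Stereochemistry: C4 from a prolinol auxiliary; C10 and C5 from C4 by anti addition in the lactonisation; C2/C3 by exo osmylation; C9/C8 by the cis-fused [2+2]; C8 (re-formed) and C13 by ring constraints in the cascade.
5. C6 is set last by thermodynamic equilibration, so the epimer mixtures at C6, C8 and C12 carried through steps 11–15 converge on one isomer.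

Key step: step 15

Remark: positions are numbered as in the gibberellane skeleton of the target (C1–C19, lactone C19–O–C10, C7 acid on C6); α is the face of the lactone oxygen on C10.
Remark: the auxiliary enantiomer used from step 1 is the one that delivers the methyl group to the face that gives the C4 configuration drawn for 8.

Step 1
Reactants: 1 3-bromo-2-methylbenzoic acid; 2 2-(methoxymethyl)pyrrolidine (enantiomer selected for the drawn C4 configuration of 8)
Product: 3 N-(3-bromo-2-methylbenzoyl)-2-(methoxymethyl)pyrrolidine
Conditions: (COCl)2, DMF (cat.), CH2Cl2, 0 °C to rt; then 2, Et3N, CH2Cl2, 0 °C to rt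
Reagents that add atoms: none
Why: amide formation through the acid chloride attaches the auxiliary that later controls the quaternary centre C4; no stereocentre is formed.

Step 2
Reactants: 3 bromo amide; 4 potassium [2-(benzyloxy)ethyl]trifluoroborate
Product: 5 N-{3-[2-(benzyloxy)ethyl]-2-methylbenzoyl}-2-(methoxymethyl)pyrrolidine
Conditions: PdCl2[P(t-Bu)2(4-Me2NC6H4)]2 (5 mol %), Cs2CO3, toluene/H2O (4:1), 100 °C
Reagents that add atoms: none
Why: Suzuki–Miyaura coupling of an aryl bromide with a primary alkyltrifluoroborate installs C9–C11 as a protected 2-hydroxyethyl arm, the β-alkoxyethyl borate being stable to β-elimination under these conditions.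

Step 3
Reactants: 5 benzyl ether amide
Product: 6 2-{2-[2-(benzyloxy)ethyl]-6-[2-(methoxymethyl)pyrrolidine-1-carbonyl]phenyl}acetic acid
Conditions: LDA, THF, −78 °C; CO2; aq. HCl
Reagents that add atoms: carbon dioxide, O=C=O
Why: amide-directed lateral lithiation of the o-toluamide methyl group followed by carboxylation introduces C6–C7 at the methyl group that the carboxamide acidifies and coordinates, not at the remote benzylic CH2.

Step 4
Reactants: 6 benzyl ether acid
Product: 7 2-{2-(2-hydroxyethyl)-6-[2-(methoxymethyl)pyrrolidine-1-carbonyl]phenyl}acetic acid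
Conditions: H2 (1 atm), Pd/C, MeOH, rt
Reagents that add atoms: none
Why: hydrogenolysis frees the alcohol now, so that no benzyl anion (and hence no amide base) is generated in the dissolving-metal step that follows.

Step 5
Reactants: 7 hydroxy acid
Product: 8 2-{(6R)-2-(2-hydroxyethyl)-6-methyl-6-[2-(methoxymethyl)pyrrolidine-1-carbonyl]cyclohexa-1,4-dien-1-yl}acetic acid (ring A as 2,3- and 5,10-diene, C4 quaternary)
Conditions: KH (2 equiv), THF, 0 °C; K, NH3/THF, t-BuOH (1 equiv), −78 °C; piperylene; MeI, −78 °C; NH4Cl; aq. HCl
Reagents that add atoms: iodomethane, CI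
Why: auxiliary-controlled Birch reduction–alkylation of a chiral benzamide: the carboxamide directs reduction to C4/C1, and the potassium amide enolate, chelated by the methoxymethyl arm, is methylated on one face to set C4, while the carboxylate and alkoxide side chains stay inert as potassium salts.

Step 6
Reactants: 8 dienyl hydroxy acid
Product: 9 seven-membered lactone of 8 (C7 carboxyl esterified by the C11 hydroxyl across the C5=C10 alkene)
Conditions: EDC·HCl, DMAP, CH2Cl2 (0.005 M), rt
Reagents that add atoms: none
Why: Steglich-type lactonisation at high dilution, helped by the cis disposition of the two arms on the tetrasubstituted alkene, builds a temporary ring that masks both the C7 acid and the C11 alcohol from the cation chemistry of step 7.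

Step 7
Reactants: 9 lactone amide
Product: 11 bis-lactone: ring A 2,3-ene bridged by the 19,10-γ-lactone (4β-methyl, O-10α, H-5β) with the seven-membered C7–O–C11 lactone retained, via iminium ether triflate 10 (not isolated)
Conditions: TfOH, CH2Cl2, −20 °C to rt; then H2O/THF; aq. NaHCO3
Reagents that add atoms: water, O
Why: amide-assisted protio-lactonisation: protonation of the tetrasubstituted alkene at C5 gives the tertiary C10 cation, the amide oxygen traps it (five-membered ring) and water hydrolyses the iminium ether with loss of the auxiliary; the γ-lactone geometry allows only anti addition, so O-10α and H-5β follow from C4.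

Step 8
Reactants: 11 bis-lactone alkene
Product: 12 2β,3β-diol of 11
Conditions: OsO4 (2 mol %), NMO, acetone/H2O, rt
Reagents that add atoms: N-methylmorpholine N-oxide, C[N+]1([O-])CCOCC1; water, O
Why: catalytic osmylation should take the exo face of the bridged lactone (syn to the one-atom bridge C5, anti to the O–C19 bridge that lies under C2), giving the cis-2β,3β-diol.

Step 9
Reactants: 12 diol
Product: 13 2β,3β-O-isopropylidene derivative of 12
Conditions: Me2C(OMe)2, PPTS (cat.), CH2Cl2, rt
Reagents that add atoms: 2,2-dimethoxypropane, COC(C)(C)OC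
Why: acetonide formation on the cis-diol protects it against the bases, Tf2O and Grignard reagent to come and later blocks retro-aldol cleavage at C3.

Step 10
Reactants: 13 acetonide bis-lactone
Product: 15 (10-vinyl ring A lactone acetonide)-5-yl acetic acid (C9=C11 vinyl on C10, free C7 acid on C6H2), via phenylselenide acid 14 (not isolated)
Conditions: PhSeSePh, Na, THF then HMPA, 65 °C; then 30% H2O2, pyridine, THF, 0 to 40 °C; aq. HCl
Reagents that add atoms: none
Why: the soft selenolate opens the seven-membered lactone by alkyl–oxygen cleavage at primary C11 (the tertiary C10–O of the bridged lactone cannot react in this way), and selenoxide syn-elimination then gives the vinyl group while the C7 acid is set free.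

Step 11
Reactants: 15 vinyl acid; 16 2-bromo-N,N-dimethylacetamide; 17 propargyl bromide
Product: 19 acid amide with C8 (bearing H, propargyl and the C12 dimethylamide) attached to C6 (mixture at C6 and C8), via mono-alkylated acid 18 (not isolated)
Conditions: LDA (2.2 equiv), THF/DMPU, −78 to 0 °C; 16, −78 °C to rt; LDA (1.2 equiv), −78 °C; 17, −78 to 0 °C; aq. HCl
Reagents that add atoms: none
Why: alkylation of the carboxylic acid dianion at C6 with the α-bromoamide, then deprotonation of the accessible amide CH2 (the C6–H is now a hindered methine next to a carboxylate) and propargylation; C6 and C8 are left as mixtures because C8 becomes sp2 in step 13 and C6 is equilibrated in step 16.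

Step 12
Reactants: 19 acid amide
Product: 20 methyl ester of 19
Conditions: TMSCHN2, toluene/MeOH, 0 °C
Reagents that add atoms: trimethylsilyldiazomethane, C[Si](C)(C)C=[N+]=[N-]
Why: neutral esterification removes the free acid, which would not survive Tf2O.

Step 13
Reactants: 20 ester amide
Product: 22 cyclobutanone: ring B closed and cis-fused at C8–C9 to a cyclobutanone (C12=O on C8, C11 on C9; 8β-propargyl, H-9β, four-membered ring on the α-face; C6 epimers), via cyclobutaniminium triflate 21 (not isolated)
Conditions: Tf2O, 2,4,6-collidine, ClCH2CH2Cl, 0 to 80 °C; then aq. NaHCO3, rt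
Reagents that add atoms: water, O
Why: intramolecular keteniminium–olefin [2+2] cycloaddition: the electrophilic C12 bonds to the terminal alkene carbon C11 and C8 to C9 across a three-atom tether, which sets C8/C9 cis; the four-membered ring should form on the face of nascent ring B that is syn to the small lactone oxygen and anti to the acetonide-bearing C1–C3 bridge.

Step 14
Reactants: 22 cyclobutanone
Product: 23 12-hydroxy-12-vinyl cyclobutanol (C12 and C6 epimers)
Conditions: CH2=CHMgBr, CeCl3, THF, −78 °C; aq. NH4Cl at −78 °C
Reagents that add atoms: vinylmagnesium bromide, C=C[Mg]Br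
Why: 1,2-addition of the vinyl organocerium to the strained ketone, far more electrophilic than the hindered ester and lactone, brings in C13 and C14; the carbinol configuration is irrelevant because C12 becomes sp2 again, and the cold quench prevents the alkoxide from lactonising onto the C7 ester.

Step 15
Reactants: 23 vinylcyclobutanol
Product: 24 methyl ester acetonide of the complete skeleton (ring C cyclohexanone with C12=O, ring D with the C16=C17 methylene; C6 epimers)
Conditions: [Ir(dF(CF3)ppy)2(5,5'-d(CF3)bpy)]PF6 (2 mol %), 2,4,6-collidine, 2,4,6-triisopropylbenzenethiol (10 mol %), PhCF3 (0.02 M), blue LEDs, rt, degassed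
Reagents that add atoms: none
Why: Proposed new method: the excited trivalent iridium photocatalyst and collidine remove the O–H hydrogen by proton-coupled electron transfer, and the alkoxy radical opens the strained four-membered ring by β-scission of C12–C8 (tertiary radical at C8 rather than primary at C11), unveiling the vinyl ketone C12(=O)–C13=C14. The nucleophilic C8 radical adds to C14 (6-endo-trig, polarity-matched; the chain hangs from the α-face of C9, so ring C closes cis to it and C8 is re-formed with C15 β), which is the known two-carbon ring expansion of 1-vinylcycloalkanols under these conditions. The α-keto radical, born only at C13, then cyclises 5-exo-dig onto the propargyl alkyne (ring D; C13 is fixed by the bridge), as in manganese triacetate or atom-transfer cyclisations of α-carbonyl radicals to bicyclo[3.2.1]octanes, and the vinyl radical takes hydrogen from the thiol, whose thiyl radical is returned by the reduced (divalent) iridium and collidinium. The step needs the C13 radical to cyclise before it is reduced: it is electrophilic and so polarity-mismatched for hydrogen transfer from the thiol, thiol and photocatalyst are kept dilute, and the alkyne sits 1,3-diaxial to C13 in the cis-fused ring. Running the two radical events in one chain has no direct precedent, although each elementary step has a close analogue.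

Step 16
Reactants: 24 methyl ester (C6 epimers)
Product: 26 7-carboxylic acid acetonide (6β, lactone intact), via 6β methyl ester 25 (not isolated)
Conditions: NaOMe, MeOH, 60 °C; then 2 M NaOH, 70 °C; aq. HCl to pH 3, 0 °C
Reagents that add atoms: sodium hydroxide, [Na+].[OH-]
Why: enolate equilibration places C7 trans to C4 on ring B (6β, away from the C18/C19 groups) before saponification; the γ-lactone, if opened by base, should reclose on acidification, and C13 (bridgehead) and C9 cannot epimerise.

Step 17
Reactants: 26 acetonide acid
Product: 27 target, 2β,3β-dihydroxy-12-oxo-16-ene C19-gibberellin 19,10-lactone 7-oic acid (CNP0307952.1)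
Conditions: AcOH/H2O (4:1), 50 °C
Reagents that add atoms: none
Why: mild acid hydrolysis of the acetonide should leave the lactone, the ketone and the exocyclic alkene untouched (the alkene cannot move into conjugation through the bridgehead C13).

**Compound list**

1 | 3-bromo-2-methylbenzoic acid | Cc1c(Br)cccc1C(=O)O | starting material
2 | 2-(methoxymethyl)pyrrolidine (one enantiomer; auxiliary stereochemistry not shown here or in 3 and 5–10) | COCC1CCCN1 | starting material
3 | N-(3-bromo-2-methylbenzoyl)-2-(methoxymethyl)pyrrolidine | Cc1c(Br)cccc1C(=O)N1CCCC1COC | intermediate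
4 | potassium [2-(benzyloxy)ethyl]trifluoroborate | [K+].F[B-](F)(F)CCOCc1ccccc1 | starting material
5 | N-{3-[2-(benzyloxy)ethyl]-2-methylbenzoyl}-2-(methoxymethyl)pyrrolidine | Cc1c(CCOCc2ccccc2)cccc1C(=O)N1CCCC1COC | intermediate
6 | 2-{2-[2-(benzyloxy)ethyl]-6-[2-(methoxymethyl)pyrrolidine-1-carbonyl]phenyl}acetic acid | OC(=O)Cc1c(CCOCc2ccccc2)cccc1C(=O)N1CCCC1COC | intermediate
7 | 2-{2-(2-hydroxyethyl)-6-[2-(methoxymethyl)pyrrolidine-1-carbonyl]phenyl}acetic acid | OC(=O)Cc1c(CCO)cccc1C(=O)N1CCCC1COC | intermediate
8 | 2-{(6R)-2-(2-hydroxyethyl)-6-methyl-6-[2-(methoxymethyl)pyrrolidine-1-carbonyl]cyclohexa-1,4-dien-1-yl}acetic acid | OCCC1=C(CC(=O)O)[C@](C)(C(=O)N2CCCC2COC)C=CC1 | intermediate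
9 | seven-membered C7–O–C11 lactone of 8 | O=C1OCCC2=C(C1)[C@](C)(C(=O)N3CCCC3COC)C=CC2 | intermediate
10 | cyclic iminium ether triflate (C19=N+ of the auxiliary, ring oxygen on C10, H-5β) | O=C1OCC[C@@]23CC=C[C@@](C)(C(=[N+]4CCCC4COC)O2)[C@H]3C1.[O-]S(=O)(=O)C(F)(F)F | intermediate
11 | bis-lactone, ring A 2,3-ene with 19,10-γ-lactone (4β-Me, O-10α, H-5β) and seven-membered C7–O–C11 lactone | O=C1OCC[C@@]23CC=C[C@@](C)(C(=O)O2)[C@H]3C1 | intermediate
12 | 2β,3β-diol of 11 | O=C1OCC[C@@]23C[C@H](O)[C@H](O)[C@@](C)(C(=O)O2)[C@H]3C1 | intermediate
13 | 2β,3β-O-isopropylidene derivative of 12 | O=C1OCC[C@@]23C[C@@H]4OC(C)(C)O[C@@H]4[C@@](C)(C(=O)O2)[C@H]3C1 | intermediate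
14 | C11 phenylselenide C7 acid (sodium salt in the flask) | c1ccccc1[Se]CC[C@@]23C[C@@H]4OC(C)(C)O[C@@H]4[C@@](C)(C(=O)O2)[C@H]3CC(=O)O | intermediate
15 | 10-vinyl ring A lactone acetonide with CH2CO2H (C6, C7) on C5 | C=C[C@@]23C[C@@H]4OC(C)(C)O[C@@H]4[C@@](C)(C(=O)O2)[C@H]3CC(=O)O | intermediate
16 | 2-bromo-N,N-dimethylacetamide | CN(C)C(=O)CBr | starting material
17 | propargyl bromide (3-bromoprop-1-yne) | C#CCBr | starting material
18 | C6-(dimethylcarbamoylmethyl) acid (dilithium salt in the flask; C6 epimers) | C=C[C@@]23C[C@@H]4OC(C)(C)O[C@@H]4[C@@](C)(C(=O)O2)[C@H]3C(CC(=O)N(C)C)C(=O)O | intermediate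
19 | acid with C8 bearing propargyl and the C12 dimethylamide (mixture at C6 and C8) | C=C[C@@]23C[C@@H]4OC(C)(C)O[C@@H]4[C@@](C)(C(=O)O2)[C@H]3C(C(CC#C)C(=O)N(C)C)C(=O)O | intermediate
20 | methyl ester of 19 | C=C[C@@]23C[C@@H]4OC(C)(C)O[C@@H]4[C@@](C)(C(=O)O2)[C@H]3C(C(CC#C)C(=O)N(C)C)C(=O)OC | intermediate
21 | cyclobutaniminium triflate (N,N-dimethyliminium at C12) | C#CC[C@]12C(=[N+](C)C)C[C@H]1[C@@]34C[C@@H]5OC(C)(C)O[C@@H]5[C@@](C)(C(=O)O3)[C@H]4C2C(=O)OC.[O-]S(=O)(=O)C(F)(F)F | intermediate
22 | cyclobutanone cis-fused to ring B at C8–C9 (8β-propargyl, H-9β, C12=O; C6 epimers) | C#CC[C@]12C(=O)C[C@H]1[C@@]34C[C@@H]5OC(C)(C)O[C@@H]5[C@@](C)(C(=O)O3)[C@H]4C2C(=O)OC | intermediate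
23 | 12-hydroxy-12-vinyl cyclobutanol (C12 and C6 epimers) | C#CC[C@]12C(O)(C=C)C[C@H]1[C@@]34C[C@@H]5OC(C)(C)O[C@@H]5[C@@](C)(C(=O)O3)[C@H]4C2C(=O)OC | intermediate
24 | methyl ester acetonide of the target skeleton (C6 epimers) | C=C1C[C@]23C[C@H]1C(=O)C[C@H]2[C@@]12C[C@@H]4OC(C)(C)O[C@@H]4[C@@](C)(C(=O)O1)[C@H]2C3C(=O)OC | intermediate
25 | 6β methyl ester acetonide | C=C1C[C@]23C[C@H]1C(=O)C[C@H]2[C@@]12C[C@@H]4OC(C)(C)O[C@@H]4[C@@](C)(C(=O)O1)[C@H]2[C@@H]3C(=O)OC | intermediate
26 | 7-carboxylic acid acetonide | C=C1C[C@]23C[C@H]1C(=O)C[C@H]2[C@@]12C[C@@H]4OC(C)(C)O[C@@H]4[C@@](C)(C(=O)O1)[C@H]2[C@@H]3C(=O)O | intermediate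
27 | CNP0307952.1, 2β,3β-dihydroxy-12-oxo-16-ene C19-gibberellin 19,10-lactone 7-oic acid | C=C1C[C@]23C[C@H]1C(=O)C[C@H]2[C@@]12C[C@H](O)[C@H](O)[C@@](C)(C(=O)O1)[C@H]2[C@@H]3C(=O)O | target

**Step count and risks**

Total step count: 17. Longest linear sequence: 17 steps (from 1 to 27; compounds 2, 4, 16 and 17 are purchased).

The three steps most likely to fail:

Step 15 (proposed new method). The C13 α-keto radical may be reduced by the reduced photocatalyst or the thiol before it closes onto the alkyne, or thiyl radicals may add to the alkyne, so that only ring expansion occurs. The fallback, built from known reactions, closes ring D by ionic means. It sets out from 23: the established two-carbon ring expansion under the same photocatalyst with a higher thiol loading should give the cis-fused hydrindanone F1 with the propargyl group untouched. Kinetic enolisation with KHMDS and TBSCl at −78 °C, away from C11 (shielded by C9 and C10), should give the C12=C13 silyl enol ether F2. Ph3PAuNTf2 (cat.) in CH2Cl2/MeOH then effects the 5-exo-dig Conia-ene-type carbocyclisation of the enol silane onto the terminal alkyne and comes back to the route at 24.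

Step 13. The cycloaddition may show poor facial selectivity with respect to ring A, or the activated amide may be intercepted by the neighbouring ester carbonyl. The fallback replaces substrate control by auxiliary control and sets out from 15. Bromoacetyl bromide and (2R,5R)-2,5-dimethylpyrrolidine give the C2-symmetric bromoacetamide F3. It is used in place of 16 in the two-stage alkylation, giving through the mono-alkylated acid F4 (not isolated) the propargylated acid F5, which is esterified to the methyl ester F6. Tf2O/collidine then generates a chiral keteniminium salt whose [2+2] cycloaddition gives the cyclobutaniminium triflate F7; hydrolysis comes back to the route at 22. The enantiomer of the amine that reinforces the substrate bias would be chosen.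

Step 7. The cyclohexadienyl cation may rearrange (methyl or acyl shift with aromatisation) or the amide may lactonise onto C2 before the C10 cation is trapped. The fallback avoids strong acid and sets out from 9. Iodolactonisation (I2, THF/H2O, NaHCO3) of the electron-rich tetrasubstituted alkene should give, with loss of the auxiliary, the C5-iodo γ-lactone F8. Radical deiodination with Bu3SnH/AIBN then comes back to the route at 11; the seven-membered lactone shields the α-side of the C5 radical, so hydrogen should arrive from the β-face.

Further compounds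
F1 | step 15 | ring-expanded cis-hydrindanone (C12 ketone, 8β-propargyl, ring D open; C6 epimers) | C#CC[C@]12CCC(=O)C[C@H]1[C@@]34C[C@@H]5OC(C)(C)O[C@@H]5[C@@](C)(C(=O)O3)[C@H]4C2C(=O)OC
F2 | step 15 | C12=C13 tert-butyldimethylsilyl enol ether of F1 | C#CC[C@]12CC=C(O[Si](C)(C)C(C)(C)C)C[C@H]1[C@@]34C[C@@H]5OC(C)(C)O[C@@H]5[C@@](C)(C(=O)O3)[C@H]4C2C(=O)OC
F3 | step 13 | 2-bromo-1-[(2R,5R)-2,5-dimethylpyrrolidin-1-yl]ethan-1-one | BrCC(=O)N1[C@H](C)CC[C@H]1C
F4 | step 13 | C6-alkylated acid with the (2R,5R)-2,5-dimethylpyrrolidine amide (dilithium salt in the flask; C6 epimers) | C=C[C@@]23C[C@@H]4OC(C)(C)O[C@@H]4[C@@](C)(C(=O)O2)[C@H]3C(CC(=O)N5[C@H](C)CC[C@H]5C)C(=O)O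
F5 | step 13 | propargylated acid with the (2R,5R)-2,5-dimethylpyrrolidine amide (mixture at C6 and C8) | C=C[C@@]23C[C@@H]4OC(C)(C)O[C@@H]4[C@@](C)(C(=O)O2)[C@H]3C(C(CC#C)C(=O)N5[C@H](C)CC[C@H]5C)C(=O)O
F6 | step 13 | methyl ester of F5 | C=C[C@@]23C[C@@H]4OC(C)(C)O[C@@H]4[C@@](C)(C(=O)O2)[C@H]3C(C(CC#C)C(=O)N5[C@H](C)CC[C@H]5C)C(=O)OC
F7 | step 13 | cyclobutaniminium triflate with the (2R,5R)-2,5-dimethylpyrrolidinium unit at C12 | C#CC[C@]12C(=[N+]6[C@H](C)CC[C@H]6C)C[C@H]1[C@@]34C[C@@H]5OC(C)(C)O[C@@H]5[C@@](C)(C(=O)O3)[C@H]4C2C(=O)OC.[O-]S(=O)(=O)C(F)(F)F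
F8 | step 7 | 5β-iodo analogue of 11 (iodine on C5 anti to O-10) | O=C1OCC[C@@]23CC=C[C@@](C)(C(=O)O2)[C@@]3(I)C1
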